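**Retrosynthetic overview**

1. Cyclohexene numbering: C1 (CH3, alkene), C2 (alkene CH), C3, C4 (O and isopropyl), C5, C6. The enabling feature is that the ester oxygen sits on C4, homoallylic to the C1=C2 alkene (O–C4–C3–C2=C1), which is the retron of a cyclopropylcarbinyl cation.
2. Last disconnection (C4–O): a temporary C2–C4 bond folds the cyclohexene into the bicyclo[3.1.0]hexane of sabinene (cyclopropane C2–C3–C4 fused to cyclopentane C1–C2–C4–C5–C6). Acid-catalysed addition of the benzoic acid reopens C2–C4 with inversion at C4.
3. Sabinene ⇐ sabina ketone (Wittig) ⇐ bicyclo[3.1.0]hexan-2-ol (oxidation).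
4. Key (3+3) union in one flask: (R)-epichlorohydrin supplies C6–C1–C2 and a 2-isopropylallyl Grignard reagent supplies C5–C4–C3. Epoxide opening forms C5–C6, then lithium-carbenoid cyclopropanation forms C2–C3 together with the temporary C2–C4 bond. Cyclopentane and cyclopropane form together; the cyclohexene appears last.
5. Acid part: 4-iodophenol ⇒ two successive ortho-prenylations (two equivalents of prenyl bromide) ⇒ hydroxycarbonylation; the arene ring is bought.

Key step: step 3

Assumption: the acid-catalysed opening of the sabinene cyclopropane by a carboxylic acid is taken to follow the same invertive course at the isopropyl-bearing carbon as the acid hydration of sabinene to terpinen-4-ol.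

**Route**

Step 1
Reactants: 1 prop-2-yn-1-ol; 2 isopropylmagnesium chloride
Product: 4 3-methyl-2-methylidenebutan-1-ol, via alkenylmagnesium alkoxide 3 (not isolated)
Conditions: iPrMgCl (2.5 equiv), CuI (10 mol %), Et2O, −10 °C → reflux; then cold dilute HCl
Reagents that add atoms: none
Why: Copper-catalysed anti-carbomagnesiation of the propargylic magnesium alkoxide places the isopropyl group on the internal alkyne carbon through a five-membered magnesium chelate, and protonolysis of the C–Mg bond should give the 2-substituted allylic alcohol; no stereocentre is formed.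

Step 2
Reactants: 4 3-methyl-2-methylidenebutan-1-ol
Product: 5 2-(chloromethyl)-3-methylbut-1-ene
Conditions: PPh3, CCl4, reflux; distil
Reagents that add atoms: tetrachloromethane, ClC(Cl)(Cl)Cl
Why: Appel reaction of the primary allylic alcohol under neutral conditions, which avoids HCl addition to the 1,1-disubstituted alkene; the two CH2 termini of the allyl unit are equivalent, so SN2 and SN2' paths give the same chloride.

Step 3
Reactants: 5 2-(chloromethyl)-3-methylbut-1-ene; 6 (2R)-2-(chloromethyl)oxirane [(R)-epichlorohydrin]
Product: 10 (1R,2R,5S)-5-(propan-2-yl)bicyclo[3.1.0]hexan-2-ol, via allylic Grignard reagent 7 (not isolated), via chlorohydrin magnesium alkoxide 8 (not isolated), via terminal epoxide 9 (not isolated)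
Conditions: Mg, Et2O, 0 °C; add to 6, Et2O/MTBE, −40 → 0 °C; then lithium 2,2,6,6-tetramethylpiperidide (LiTMP, 3.5 equiv), MTBE, 0 °C → rt, same flask; H2O
Reagents that add atoms: none
Why: The allylic Grignard reagent 7 opens 6 at its unsubstituted ring carbon (future C5–C6 bond), alkoxide 8 closes to epoxide 9, LiTMP removes the epoxide CH2 hydrogen trans to the chain, and the α-lithiated epoxide adds as a carbenoid to the tethered 1,1-disubstituted alkene (future C2–C3 bond plus the temporary C2–C4 bond) while its ring C–O bond breaks to leave the lithium alkoxide. The closest known reaction type is the lithium amide-induced intramolecular cyclopropanation of unsaturated terminal epoxides and of their chlorohydrins, fed here directly by a Grignard opening of epichlorohydrin. The cyclopentane closes 5-exo-trig by bonding of the internal alkene carbon to the carbenoid carbon, and the cyclopropane closes in the same [2+1] event at the alkene CH2, cis fusion being the only possibility. The carbinol centre is that of 6, untouched because both substitutions occur at CH2 groups, and it sets both bridgeheads: trans-lithiation and backside attack of the alkene on the carbenoid C–O bond place the cyclopropane anti to the oxygen, which should give the (1R,2R,5S) isomer. The step needs the Grignard reagent to attack the epoxide CH2 and not the C–Cl carbon (which would lead to the enantiomer), secured by the higher reactivity of the strained ring toward allylmagnesium halides at low temperature; it also needs cyclopropanation to outrun β-elimination and amide addition, secured by the hindered amide and the short tether to an electron-rich alkene.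

Step 4
Reactants: 10 (1R,2R,5S)-5-(propan-2-yl)bicyclo[3.1.0]hexan-2-ol
Product: 11 (1R,5S)-5-(propan-2-yl)bicyclo[3.1.0]hexan-2-one
Conditions: TEMPO (2 mol %), KBr (10 mol %), NaOCl, NaHCO3, CH2Cl2/H2O, 0 °C
Reagents that add atoms: none
Why: Anelli oxidation (TEMPO/NaOCl) of the secondary cyclopropylcarbinol should give the ketone; the carbinol centre is removed, and the bridgeheads (one quaternary, one on the cyclopropane of a cis-fused bicycle) cannot epimerise.

Step 5
Reactants: 11 (1R,5S)-5-(propan-2-yl)bicyclo[3.1.0]hexan-2-one
Product: 12 (1S,5S)-4-methylidene-1-(propan-2-yl)bicyclo[3.1.0]hexane [(1S,5S)-sabinene]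
Conditions: Ph3PCH3Br, KOtBu, Et2O, 0 °C → rt; careful concentration (volatile)
Reagents that add atoms: methyltriphenylphosphonium bromide, C[P+](c1ccccc1)(c1ccccc1)c1ccccc1.[Br-]
Why: Wittig methylenation of the ketone should give the exocyclic alkene; only the ring CH2 is readily enolisable, so no stereocentre is at risk (the descriptors change only because of numbering and priorities).

Step 6
Reactants: 13 4-iodophenol; 14 1-bromo-3-methylbut-2-ene (prenyl bromide, first equivalent)
Product: 16 4-iodo-2,6-bis(3-methylbut-2-en-1-yl)phenol, via mono-prenylated iodophenol 15 (not isolated)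
Conditions: NaH (1.1 equiv), toluene, 0 °C, then 14 (1.1 equiv), rt; second charge of NaH (1.1 equiv) and 14 (1.1 equiv), same flask, rt; aq NH4Cl
Reagents that add atoms: 1-bromo-3-methylbut-2-ene (second equivalent), CC(C)=CCBr
Why: Ortho-selective C-alkylation of the sodium phenoxide by the primary allylic bromide in a non-polar solvent (tight ion pair, SN2 at carbon, then rearomatisation) is run twice in the same flask, with one equivalent of base and of 14 for each ortho position, so the two prenyl groups of 16 come from two equivalents of 14; the para position is blocked by iodine.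

Step 7
Reactants: 16 4-iodo-2,6-bis(3-methylbut-2-en-1-yl)phenol
Product: 17 4-hydroxy-3,5-bis(3-methylbut-2-en-1-yl)benzoic acid
Conditions: Pd(OAc)2 (3 mol %), Xantphos (4 mol %), CO (1 atm), K2CO3, 1,4-dioxane/H2O, 80 °C; then aq citric acid
Reagents that add atoms: carbon monoxide, [C-]#[O+]; water, O
Why: Palladium-catalysed hydroxycarbonylation of the aryl iodide (oxidative addition, CO insertion, hydrolysis of the acylpalladium) should give the benzoic acid; the prenyl groups are meta to the acylpalladium and cannot cyclise onto it.

Step 8
Reactants: 12 (1S,5S)-sabinene; 17 4-hydroxy-3,5-bis(3-methylbut-2-en-1-yl)benzoic acid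
Product: 18 (1R)-4-methyl-1-(propan-2-yl)cyclohex-3-en-1-yl 4-hydroxy-3,5-bis(3-methylbut-2-en-1-yl)benzoate (target)
Conditions: (PhO)2P(O)OH (5 mol %), CH2Cl2, −20 → 0 °C
Reagents that add atoms: none
Why: Acid-catalysed hydroacyloxylation with cyclopropylcarbinyl-to-homoallyl opening (the course of the acid hydration of sabinene to terpinen-4-ol): protonation of the strained exocyclic alkene, far more basic than the prenyl alkenes, gives the tertiary cyclopropylcarbinyl cation, and the carboxylic acid attacks the isopropyl-bearing cyclopropane carbon anti to the C–C bond that breaks, so that strain is released, the cyclohexene with its C1=C2 alkene appears and the C–O stereocentre should be set as (R) by inversion of the (1S) bridgehead.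

**Compound list**

1 | prop-2-yn-1-ol | C#CCO | starting material
2 | isopropylmagnesium chloride | CC(C)[Mg]Cl | starting material
3 | chloromagnesium (2Z)-3-(chloromagnesio)-2-(propan-2-yl)prop-2-en-1-olate | Cl[Mg]/C=C(\CO[Mg]Cl)C(C)C | intermediate
4 | 3-methyl-2-methylidenebutan-1-ol | CC(C)C(=C)CO | intermediate
5 | 2-(chloromethyl)-3-methylbut-1-ene | CC(C)C(=C)CCl | intermediate
6 | (2R)-2-(chloromethyl)oxirane | ClC[C@H]1CO1 | starting material
7 | [2-(propan-2-yl)prop-2-en-1-yl]magnesium chloride | CC(C)C(=C)C[Mg]Cl | intermediate
8 | chloromagnesium (2R)-1-chloro-6-methyl-5-methylideneheptan-2-olate | ClC[C@H](O[Mg]Cl)CCC(=C)C(C)C | intermediate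
9 | (2R)-2-(4-methyl-3-methylidenepentyl)oxirane | CC(C)C(=C)CC[C@@H]1CO1 | intermediate
10 | (1R,2R,5S)-5-(propan-2-yl)bicyclo[3.1.0]hexan-2-ol | CC(C)[C@@]12CC[C@@H](O)[C@@H]1C2 | intermediate
11 | (1R,5S)-5-(propan-2-yl)bicyclo[3.1.0]hexan-2-one | CC(C)[C@@]12CCC(=O)[C@@H]1C2 | intermediate
12 | (1S,5S)-4-methylidene-1-(propan-2-yl)bicyclo[3.1.0]hexane | CC(C)[C@@]12CCC(=C)[C@@H]1C2 | intermediate
13 | 4-iodophenol | Oc1ccc(I)cc1 | starting material
14 | 1-bromo-3-methylbut-2-ene | CC(C)=CCBr | starting material
15 | 4-iodo-2-(3-methylbut-2-en-1-yl)phenol | CC(C)=CCc1cc(I)ccc1O | intermediate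
16 | 4-iodo-2,6-bis(3-methylbut-2-en-1-yl)phenol | CC(C)=CCc1cc(I)cc(CC=C(C)C)c1O | intermediate
17 | 4-hydroxy-3,5-bis(3-methylbut-2-en-1-yl)benzoic acid | CC(C)=CCc1cc(C(=O)O)cc(CC=C(C)C)c1O | intermediate
18 | (1R)-4-methyl-1-(propan-2-yl)cyclohex-3-en-1-yl 4-hydroxy-3,5-bis(3-methylbut-2-en-1-yl)benzoate | CC(C)=CCc1cc(C(=O)O[C@@]2(C(C)C)CC=C(C)CC2)cc(CC=C(C)C)c1O | target

**Step count and risks**

Total step count: 8. Longest linear sequence: 6 steps (steps 1, 2, 3, 4, 5 and 8); the acid branch (steps 6 and 7) joins at step 8.

The three steps most likely to fail: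

Step 8. The ring-opened tertiary cation may lose a proton to terpinenes faster than the acid captures it. The acid catalyst may also trigger cyclisation of the ortho-prenyl phenol onto its own alkene. Complete opening of the cation before capture would erode the enantiomeric purity. The fallback forms the acyl C–O bond on a pre-made tertiary alcohol instead; it sets out from 12 and 17 and comes back at 18. Compound 12 is hydrated (dilute H2SO4, acetone/H2O, 0 °C → rt, the classical acid hydration of sabinene) to (1R)-4-methyl-1-(propan-2-yl)cyclohex-3-en-1-ol F1. Compound 17 is acetylated at the phenol (Ac2O, pyridine; aqueous work-up) to 4-(acetyloxy)-3,5-bis(3-methylbut-2-en-1-yl)benzoic acid F2. Yamaguchi esterification of F2 with F1 (2,4,6-trichlorobenzoyl chloride, Et3N, then stoichiometric DMAP, toluene, warming as needed for the tertiary alcohol) should give (1R)-4-methyl-1-(propan-2-yl)cyclohex-3-en-1-yl 4-(acetyloxy)-3,5-bis(3-methylbut-2-en-1-yl)benzoate F3. Methanolysis of the aryl acetate (K2CO3, MeOH, 0 °C) then returns 18.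

Step 3. Magnesium salts may slow the closure of the chlorohydrin alkoxide and aggregate with the lithium amide, so that the lithiated epoxide eliminates or adds the amide instead of cyclopropanating. Direct displacement of chloride by the Grignard reagent would lower the enantiomeric purity. The fallback uses a metal carbene from a diazoketone in place of the lithiated epoxide; it sets out from 4 and comes back at 11. Johnson–Claisen rearrangement of 4 (triethyl orthoacetate, cat. propionic acid, 140 °C) should give ethyl 5-methyl-4-methylidenehexanoate F4. Saponification (LiOH, THF/H2O) gives 5-methyl-4-methylidenehexanoic acid F5, and oxalyl chloride (cat. DMF, CH2Cl2) gives 5-methyl-4-methylidenehexanoyl chloride F6. Diazomethane (Et2O, 0 °C) gives 1-diazo-6-methyl-5-methylideneheptan-2-one F7. Intramolecular cyclopropanation catalysed by CuOTf and a chiral bis(oxazoline) ligand of the appropriate antipode should then give 11, possibly with lower enantiomeric purity than the main route.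

Step 6. O-alkylation may compete with ortho C-alkylation, and the second alkylation may stop at the mono-prenylated phenol or overrun to dienones, so that little of the 2,6-dialkylated phenol forms. The fallback builds both aryl–prenyl bonds by cross-coupling; it sets out from 14 and comes back at 17, bypassing 15, 16 and step 7. Zinc insertion into 14 (Zn, LiCl, THF) gives (3-methylbut-2-en-1-yl)zinc bromide F8. Linear-selective Negishi coupling (Pd(OAc)2, CPhos, THF) of F8 with purchased methyl 3,5-dibromo-4-hydroxybenzoate F9, taken as its sodium phenoxide (NaH), should give methyl 4-hydroxy-3,5-bis(3-methylbut-2-en-1-yl)benzoate F10. Saponification (LiOH, THF/H2O, then aq citric acid) gives 17.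

**Further compounds**

F1 | step 8 | (1R)-4-methyl-1-(propan-2-yl)cyclohex-3-en-1-ol | O[C@@]1(C(C)C)CC=C(C)CC1
F2 | step 8 | 4-(acetyloxy)-3,5-bis(3-methylbut-2-en-1-yl)benzoic acid | CC(C)=CCc1cc(C(=O)O)cc(CC=C(C)C)c1OC(C)=O
F3 | step 8 | (1R)-4-methyl-1-(propan-2-yl)cyclohex-3-en-1-yl 4-(acetyloxy)-3,5-bis(3-methylbut-2-en-1-yl)benzoate | CC(C)=CCc1cc(C(=O)O[C@@]2(C(C)C)CC=C(C)CC2)cc(CC=C(C)C)c1OC(C)=O
F4 | step 3 | ethyl 5-methyl-4-methylidenehexanoate | CCOC(=O)CCC(=C)C(C)C
F5 | step 3 | 5-methyl-4-methylidenehexanoic acid | OC(=O)CCC(=C)C(C)C
F6 | step 3 | 5-methyl-4-methylidenehexanoyl chloride | ClC(=O)CCC(=C)C(C)C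
F7 | step 3 | 1-diazo-6-methyl-5-methylideneheptan-2-one | CC(C)C(=C)CCC(=O)C=[N+]=[N-]
F8 | step 6 | (3-methylbut-2-en-1-yl)zinc bromide | CC(C)=CC[Zn]Br
F9 | step 6 | methyl 3,5-dibromo-4-hydroxybenzoate (purchased) | COC(=O)c1cc(Br)c(O)c(Br)c1
F10 | step 6 | methyl 4-hydroxy-3,5-bis(3-methylbut-2-en-1-yl)benzoate | COC(=O)c1cc(CC=C(C)C)c(O)c(CC=C(C)C)c1
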